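**Retrosynthetic overview**
- Feature: the free 4-OH of the pendant syringyl ring is para to C1, so C1 is a latent para-quinone methide carbon. C2, C3 and their CH2OH and CHO carbons are the four carbons of succinaldehyde, and C4 is the formyl carbon of ring A.
- Key disconnection: C1–C2 (enamine 1,6-addition) and C3=C4 (aldol condensation) in one operation. It closes ring B (C1–C2–C3–C4–C4a–C8a), the only ring formed; both arenes come from syringaldehyde.
- The quinone methide is released in the flask from a lactol, made by Br/Li exchange on a bromo acetal of O-benzylsyringaldehyde and addition to O-silylsyringaldehyde.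
- End game: selective borohydride reduction of the saturated C2 aldehyde, then BCl3 cleavage of the C7 benzyl ether.

Key step: step 8

Assumption: induction at the quinone methide carbon is taken to follow the synclinal enamine topology established for nitroalkene acceptors, which assigns the (R)-catalyst to the (1S,2R) series; locants C1–C8a follow the lignan numbering used above throughout.

**Step 1**
Reactants: 1 syringaldehyde
Product: 2 4-(benzyloxy)-3,5-dimethoxybenzaldehyde
Conditions: BnBr, K2CO3, DMF, 60 °C
Reagents that add atoms: benzyl bromide, BrCc1ccccc1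
Why: Williamson etherification of the acidic phenoxide (para-formyl phenol) should proceed cleanly and masks the ring A hydroxyl for the organolithium step.

**Step 2**
Reactants: 2 4-(benzyloxy)-3,5-dimethoxybenzaldehyde
Product: 3 4-(benzyloxy)-2-bromo-3,5-dimethoxybenzaldehyde
Conditions: NBS (1.05 equiv), MeCN, rt, dark
Reagents that add atoms: N-bromosuccinimide, O=C1CCC(=O)N1Br
Why: Electrophilic aromatic bromination can only occur at the two equivalent free positions, each ortho and para to a methoxy group, and the polar medium in the dark should suppress radical bromination of the benzyl CH2.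

**Step 3**
Reactants: 3 4-(benzyloxy)-2-bromo-3,5-dimethoxybenzaldehyde
Product: 4 2-[4-(benzyloxy)-2-bromo-3,5-dimethoxyphenyl]-1,3-dioxolane
Conditions: HOCH2CH2OH, p-TsOH (cat.), toluene, reflux, Dean–Stark
Reagents that add atoms: ethylene glycol, OCCO
Why: Acid-catalysed acetalisation with azeotropic removal of water masks the aldehyde against the aryllithium generated next.

**Step 4**
Reactants: 1 syringaldehyde
Product: 5 4-[(tert-butyldimethylsilyl)oxy]-3,5-dimethoxybenzaldehyde
Conditions: TBSCl, imidazole, DMF, rt
Reagents that add atoms: tert-butyldimethylsilyl chloride, CC(C)(C)[Si](C)(C)Cl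
Why: Imidazole-promoted O-silylation removes the acidic proton and keeps the aldehyde electrophilic, whereas a phenoxide would deactivate it.

**Step 5**
Reactants: 4 2-[4-(benzyloxy)-2-bromo-3,5-dimethoxyphenyl]-1,3-dioxolane; 5 4-[(tert-butyldimethylsilyl)oxy]-3,5-dimethoxybenzaldehyde
Product: 7 {3-(benzyloxy)-6-(1,3-dioxolan-2-yl)-2,4-dimethoxyphenyl}{4-[(tert-butyldimethylsilyl)oxy]-3,5-dimethoxyphenyl}methanol (racemic), via aryllithium 6 (not isolated)
Conditions: n-BuLi, THF, −78 °C; then 5, −78 → −20 °C; aq. NH4Cl
Reagents that add atoms: none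
Why: Bromine–lithium exchange is faster at −78 °C than attack on the acetal or benzyl ether, and the aryllithium, chelated by the flanking methoxy and dioxolane oxygens, should add 1,2 to the aldehyde; the new carbinol centre is racemic and is erased when it becomes the sp2 methide carbon.

**Step 6**
Reactants: 7 {3-(benzyloxy)-6-(1,3-dioxolan-2-yl)-2,4-dimethoxyphenyl}{4-[(tert-butyldimethylsilyl)oxy]-3,5-dimethoxyphenyl}methanol
Product: 9 5-(benzyloxy)-3-(4-hydroxy-3,5-dimethoxyphenyl)-4,6-dimethoxy-1,3-dihydro-2-benzofuran-1-ol (lactol; diastereomer mixture; racemic), via free phenol acetal 8 (not isolated)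
Conditions: TBAF, THF, 0 °C; then 1 M aq. HCl, 0 °C → rt
Reagents that add atoms: water, O
Why: Fluoride desilylation followed by acid hydrolysis of the dioxolane should give the hydroxy aldehyde, which closes to the five-membered lactol, a para-hydroxybenzylic cyclic ether of the kind found in stable furanoid lignans; its two sp3 centres have no stereochemical consequence.

**Step 7**
Reactants: 10 2,5-dimethoxytetrahydrofuran
Product: 11 succinaldehyde
Conditions: H2O, 90 °C; distil off MeOH/H2O; vacuum distillation, use fresh
Reagents that add atoms: water, O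
Why: Hydrolysis of the cyclic bis-acetal in hot water, driven by removal of methanol, should give the monomeric dialdehyde, which is used at once to limit oligomerisation.

**Step 8**
Reactants: 9 5-(benzyloxy)-3-(4-hydroxy-3,5-dimethoxyphenyl)-4,6-dimethoxy-1,3-dihydro-2-benzofuran-1-ol; 11 succinaldehyde
Product: 14 (1S,2R)-7-(benzyloxy)-1-(4-hydroxy-3,5-dimethoxyphenyl)-6,8-dimethoxy-1,2-dihydronaphthalene-2,3-dicarbaldehyde (trans), via ortho-formyl quinone methide 12 (not isolated), via acyclic 1,6-adduct 13 (not isolated)
Conditions: (R)-2-[diphenyl(trimethylsilyloxy)methyl]pyrrolidine (20 mol%), ClCH2CO2H (20 mol%), 11 (3 equiv, slow addition), CHCl3, 0 °C → rt; then Bn2NH·CF3CO2H (20 mol%), rt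
Reagents that add atoms: none
Why: Proposed new method: the acid co-catalyst should ionise the benzylic C–O bond of lactol 9 (cation stabilised by the para-hydroxyl and by the ortho and para methoxy groups of ring A) to quinone methide 12 with its ortho-formyl group unmasked, and the enamine formed by the prolinol catalyst at one terminus of 11 adds 1,6 to the methide carbon (C1–C2), rearomatising the syringyl ring to give 13. A second enamine at the other CH2 (C3) then attacks the neighbouring aryl aldehyde in a 6-(enolexo)-exo-trig aldol closure of ring B, and loss of water to the arene-conjugated enal (C3=C4) makes the closure irreversible; the closest known reactions are the enamine-catalysed 1,6-addition and SN1-type α-alkylation of aldehydes with para-quinone methides or benzhydryl cations and the Michael/aldol-condensation annulations of succinaldehyde, which have not been merged on an ortho-formyl quinone methide. C1 is set by the catalyst, whose diphenyl(silyloxy)methyl group shields one enamine face so that, by the synclinal topology known for nitroalkene acceptors, the (R)-catalyst should deliver the (1S,2S) adduct. C2 remains α to an aldehyde, so any cis isomer should drain under the amine/acid conditions into the more stable trans isomer, in which the C1 aryl and C2 formyl groups avoid each other and the peri C8 methoxy group. The step needs the six-ring condensation through C3 to win over the five-ring aldol through C2 and over dehydration of 9 to an isobenzofuran: the five-ring aldol leaves no α-hydrogen for dehydration and reverts, and the lactol/isobenzofuran/quinone methide manifold is reversible in the wet, weakly acidic medium, so material is funnelled to the only irreversible exit. If condensation at the formyl group precedes the conjugate addition, intramolecular 1,6-addition of the remaining enamine closes the same ring and gives the same product.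

**Step 9**
Reactants: 14 (1S,2R)-7-(benzyloxy)-1-(4-hydroxy-3,5-dimethoxyphenyl)-6,8-dimethoxy-1,2-dihydronaphthalene-2,3-dicarbaldehyde
Product: 15 (1S,2R)-7-(benzyloxy)-2-(hydroxymethyl)-1-(4-hydroxy-3,5-dimethoxyphenyl)-6,8-dimethoxy-1,2-dihydronaphthalene-3-carbaldehyde
Conditions: NaBH4 (0.3 equiv), CH2Cl2/MeOH 1:1, −78 °C; then H2O
Reagents that add atoms: none
Why: Chemoselective borohydride reduction should take the saturated C2 aldehyde, because the C3 enal is conjugated through C4 to the para-benzyloxy arene and is much less electrophilic at low temperature; C2 is no longer α to a carbonyl afterwards, so the trans configuration is fixed.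

**Step 10**
Reactants: 15 (1S,2R)-7-(benzyloxy)-2-(hydroxymethyl)-1-(4-hydroxy-3,5-dimethoxyphenyl)-6,8-dimethoxy-1,2-dihydronaphthalene-3-carbaldehyde
Product: 16 (1S,2R)-7-hydroxy-2-(hydroxymethyl)-1-(4-hydroxy-3,5-dimethoxyphenyl)-6,8-dimethoxy-1,2-dihydronaphthalene-3-carbaldehyde (target)
Conditions: BCl3 (4 equiv), pentamethylbenzene (3 equiv), CH2Cl2, −78 °C; then H2O
Reagents that add atoms: none
Why: Lewis-acid debenzylation, assisted by chelation to the flanking methoxy groups and with pentamethylbenzene as a non-basic benzyl-cation scavenger, should free the C7 phenol at −78 °C without cleaving methyl ethers, reducing the alkene or touching either stereocentre.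

**Compound list**
1 | syringaldehyde | COc1cc(C=O)cc(OC)c1O | starting material
2 | 4-(benzyloxy)-3,5-dimethoxybenzaldehyde | COc1cc(C=O)cc(OC)c1OCc1ccccc1 | intermediate
3 | 4-(benzyloxy)-2-bromo-3,5-dimethoxybenzaldehyde | O=Cc1cc(OC)c(OCc2ccccc2)c(OC)c1Br | intermediate
4 | 2-[4-(benzyloxy)-2-bromo-3,5-dimethoxyphenyl]-1,3-dioxolane | COc1cc(C2OCCO2)c(Br)c(OC)c1OCc1ccccc1 | intermediate
5 | 4-[(tert-butyldimethylsilyl)oxy]-3,5-dimethoxybenzaldehyde | COc1cc(C=O)cc(OC)c1O[Si](C)(C)C(C)(C)C | intermediate
6 | [3-(benzyloxy)-6-(1,3-dioxolan-2-yl)-2,4-dimethoxyphenyl]lithium | COc1cc(C2OCCO2)c([Li])c(OC)c1OCc1ccccc1 | intermediate (not isolated)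
7 | {3-(benzyloxy)-6-(1,3-dioxolan-2-yl)-2,4-dimethoxyphenyl}{4-[(tert-butyldimethylsilyl)oxy]-3,5-dimethoxyphenyl}methanol, racemic | COc1cc(C2OCCO2)c(C(O)c2cc(OC)c(O[Si](C)(C)C(C)(C)C)c(OC)c2)c(OC)c1OCc1ccccc1 | intermediate
8 | 4-{[3-(benzyloxy)-6-(1,3-dioxolan-2-yl)-2,4-dimethoxyphenyl](hydroxy)methyl}-2,6-dimethoxyphenol, racemic | COc1cc(C2OCCO2)c(C(O)c2cc(OC)c(O)c(OC)c2)c(OC)c1OCc1ccccc1 | intermediate (not isolated)
9 | 5-(benzyloxy)-3-(4-hydroxy-3,5-dimethoxyphenyl)-4,6-dimethoxy-1,3-dihydro-2-benzofuran-1-ol, diastereomer mixture, racemic | COc1cc2C(O)OC(c3cc(OC)c(O)c(OC)c3)c2c(OC)c1OCc1ccccc1 | intermediate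
10 | 2,5-dimethoxytetrahydrofuran | COC1CCC(OC)O1 | starting material
11 | succinaldehyde | O=CCCC=O | intermediate
12 | 4-(benzyloxy)-2-[(3,5-dimethoxy-4-oxocyclohexa-2,5-dien-1-ylidene)methyl]-3,5-dimethoxybenzaldehyde | COC1=CC(=Cc2c(C=O)cc(OC)c(OCc3ccccc3)c2OC)C=C(OC)C1=O | intermediate (not isolated)
13 | (2S)-2-[(S)-[3-(benzyloxy)-6-formyl-2,4-dimethoxyphenyl](4-hydroxy-3,5-dimethoxyphenyl)methyl]butanedial | COc1cc([C@@H](c2c(C=O)cc(OC)c(OCc3ccccc3)c2OC)[C@H](CC=O)C=O)cc(OC)c1O | intermediate (not isolated)
14 | (1S,2R)-7-(benzyloxy)-1-(4-hydroxy-3,5-dimethoxyphenyl)-6,8-dimethoxy-1,2-dihydronaphthalene-2,3-dicarbaldehyde | COc1cc([C@H]2c3c(cc(OC)c(OCc4ccccc4)c3OC)C=C(C=O)[C@@H]2C=O)cc(OC)c1O | intermediate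
15 | (1S,2R)-7-(benzyloxy)-2-(hydroxymethyl)-1-(4-hydroxy-3,5-dimethoxyphenyl)-6,8-dimethoxy-1,2-dihydronaphthalene-3-carbaldehyde | COc1cc([C@H]2c3c(cc(OC)c(OCc4ccccc4)c3OC)C=C(C=O)[C@@H]2CO)cc(OC)c1O | intermediate
16 | (1S,2R)-7-hydroxy-2-(hydroxymethyl)-1-(4-hydroxy-3,5-dimethoxyphenyl)-6,8-dimethoxy-1,2-dihydronaphthalene-3-carbaldehyde | COc1cc([C@H]2c3c(cc(OC)c(O)c3OC)C=C(C=O)[C@@H]2CO)cc(OC)c1O | target

**Step count**
Total: 10 steps. Longest linear sequence: 8 steps (1, 2, 3, 5, 6, 8, 9, 10).

**Steps most likely to fail**

1. Step 8 (Proposed new method). Three processes could defeat the cascade: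
 - self-condensation of the dialdehyde partner;
 - diversion of the ionised lactol, by dehydration to an isobenzofuran or capture by the amine, before the enamine arrives;
 - incomplete facial control at C1, which would appear as low enantiomeric purity once C2 equilibrates.

 The fallback sets out from 9 and returns at 14, separating the two bond formations with known chemistry. Lactol 9 is treated under the same amine/acid conditions with the monoprotected C4 unit 4,4-dimethoxybutanal (O=CCCC(OC)OC). This known enamine 1,6-addition of a simple aldehyde should give (2S)-2-[(S)-[3-(benzyloxy)-6-formyl-2,4-dimethoxyphenyl](4-hydroxy-3,5-dimethoxyphenyl)methyl]-4,4-dimethoxybutanal F1. Because C2 of this open-chain adduct is catalyst-controlled, C1 epimers are diastereomers and can be removed by chromatography before C2 is allowed to equilibrate. Aqueous trifluoroacetic acid with dibenzylammonium trifluoroacetate should then hydrolyse the acetal and effect the intramolecular aldol condensation to 14.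

2. Step 9. The first-formed alkoxyborohydride could deliver hydride to the neighbouring enal, or the reagent could fail to discriminate between the two formyl groups, leading to over-reduction. The fallback sets out from 14 and returns at 15. Both aldehydes are reduced with excess NaBH4 in MeOH at 0 °C to [(1S,2R)-7-(benzyloxy)-1-(4-hydroxy-3,5-dimethoxyphenyl)-6,8-dimethoxy-1,2-dihydronaphthalene-2,3-diyl]dimethanol F2. The allylic, arene-conjugated C3 carbinol is then re-oxidised selectively with activated MnO2 in CH2Cl2, which leaves the saturated primary alcohol untouched.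

3. Step 6. During acetal hydrolysis the electron-rich carbinol could ionise and self-alkylate, or the lactol could dehydrate to the isobenzofuran on isolation. The fallback sets out from 7 and returns at quinone methide 12 inside step 8. Compound 7 is desilylated as in step 6 to 8. Instead of aqueous HCl, 8 is treated with sodium p-toluenesulfinate (Cc1ccc(cc1)S(=O)[O-].[Na+]) in aqueous formic acid, which cleaves the dioxolane and traps the benzylic cation as the stable sulfone 4-(benzyloxy)-2-[(4-hydroxy-3,5-dimethoxyphenyl)(4-methylbenzenesulfonyl)methyl]-3,5-dimethoxybenzaldehyde F3. In step 8, solid NaHCO3 replaces the acid co-catalyst, and base-induced 1,6-elimination of sulfinate should release 12.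

**Further compounds**
F1 | step 8 | (2S)-2-[(S)-[3-(benzyloxy)-6-formyl-2,4-dimethoxyphenyl](4-hydroxy-3,5-dimethoxyphenyl)methyl]-4,4-dimethoxybutanal | COc1cc([C@@H](c2c(C=O)cc(OC)c(OCc3ccccc3)c2OC)[C@H](CC(OC)OC)C=O)cc(OC)c1O
F2 | step 9 | [(1S,2R)-7-(benzyloxy)-1-(4-hydroxy-3,5-dimethoxyphenyl)-6,8-dimethoxy-1,2-dihydronaphthalene-2,3-diyl]dimethanol | COc1cc([C@H]2c3c(cc(OC)c(OCc4ccccc4)c3OC)C=C(CO)[C@@H]2CO)cc(OC)c1O
F3 | step 6 | 4-(benzyloxy)-2-[(4-hydroxy-3,5-dimethoxyphenyl)(4-methylbenzenesulfonyl)methyl]-3,5-dimethoxybenzaldehyde, racemic | COc1cc(C=O)c(C(c2cc(OC)c(O)c(OC)c2)S(=O)(=O)c2ccc(C)cc2)c(OC)c1OCc1ccccc1
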